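3 questions stand for 5 flasks read at 4.0 d: their order by Imd2, and the Imd2 of the first and of the last.

| flask | Imd | Rea | Lvg | remark | time |
|---|---|---|---|---|---|
| delta | 0.40 M | 0.34 M | 0.20 M | run made earlier |  |
| eta | 0.40 M | 1.4 M | 0.20 M | run made earlier |  |
| zeta | 0.40 M | 0.60 M | 0.27 M | run made earlier |  |
| blue | 0.25 M | 1.20 M | 0.100 M |  | 4.0 d |
| red | 0.60 M | 0.600 M | 0.200 M |  | 4.0 d |
| ochre | 0.25 M | 0.400 M | 0.600 M |  | 4.0 d |
| teal | 0.40 M | 0.600 M | 0.200 M |  | 4.0 d |
| amber | 0.40 M | 2.00 M | 0.400 M |  | 4.0 d |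

| run | time / d | Imd2 / % | Imd / % |
|---|---|---|---|
| delta | 0.208 | 8.6 | 91.3 |
| delta | 0.333 | 11.5 | 85.1 |
| delta | 0.625 | 17.8 | 76.8 |
| delta | 1.04 | 22.5 | 68.3 |
| delta | 1.67 | 27.0 | 58.8 |
| delta | 3.00 | 25.1 | 47.4 |
| eta | 0.500 | 38.8 | 41.8 |
| eta | 1.04 | 44.2 | 18.9 |
| eta | 1.25 | 43.9 | 14.6 |
| eta | 2.08 | 35.4 | 5.7 |
| eta | 2.50 | 29.9 | 3.9 |
| eta | 3.00 | 24.9 | 1.9 |
| zeta | 0.208 | 14.3 | 85.6 |
| zeta | 0.417 | 22.7 | 72.9 |
| zeta | 0.833 | 30.9 | 55.4 |
| zeta | 1.67 | 33.0 | 37.6 |
| zeta | 3.00 | 26.1 | 22.5 |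

(standard deviation of a reading: 0.5 percentage points)

- the flasks by amount of Imd2, in percent of the Imd charged, highest first, at 4.0 d (blue / red / ochre / teal / amber)
- the amount of Imd2, in percent of the Imd charged of the flask you put first, at 4.0 d
- the amount of Imd2, in percent of the Imd charged of the flask you put last, at 4.0 d



Imd2 is made from Imd and is then lost, so a flask's reading depends on how long its Imd2 has been exposed to that loss. The tail of the eta run shows the loss with Imd down to 5.7%: Imd2 reads 35.4% at 2.08 d and 24.9% at 3.00 d, which gives a pseudo-first-order constant of 0.382 d⁻¹ as read. Every earlier run holds Imd at 0.40 M, so the runs cannot test the part Imd plays; it is an assumption of this reckoning that the loss scales with cLvg + cImd. The exposure number S is then that constant times the time times cLvg + cImd, divided by the same sum in eta; it counts the lifetimes of Imd2 a flask has lived, and for blue it is 0.892. Teal has 1.53, red 2.04, ochre 2.17 and amber 2.04. Eta's last reading, carried back, gives a level of 78.4% at S of zero, and the Imd2 of a flask is reckoned as that level multiplied by exp(−S).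

Is one number enough? Delta and eta have equal S at 3.00 d and read 25.1% and 24.9%, but delta still holds 47.4% of Imd against 1.9% in eta. Zeta, with a larger sum, reads more Imd2, 26.1%. So S is not enough while Imd still feeds. Amber, charged with more Rea than eta, is expected to use its Imd early, whereas red and ochre lie nearer delta. This reckoning therefore commits to blue, teal, red, ochre, amber, with about 32.1% first and 10.2% last.

The forecast differs: red > teal > blue > ochre > amber, with 32% first and 1.8% last, on the ground that “red keeps more Imd feeding in”.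

The flasks give blue > teal > red > ochre > amber, with 26.9% in blue and 9.76% in amber.

    Lvg + Imd2 → Lvg.Imd2 (k = 9.30 × 10⁻⁴ M⁻¹ min⁻¹)
    Imd + Rea ⇌ Lvg + Imd2 (K = 9.50, k = 0.00100 M⁻¹ min⁻¹)
    Imd2 + Rea ⇌ Lvg + Imd3 (K = 0.150, k = 0.00130 M⁻¹ min⁻¹)

Forecast and flask part on first place, red against blue, whose S is the lowest. Blue has not come to rest at 4.0 d: it holds 26.9% of Imd2 and 56.0% of Lvg.Imd2. Ten times the time lifts its S to 8.92, for which the reckoning gives 0.0105%, yet blue then holds more, 0.778% of Imd2, with 98.1% of Lvg.Imd2. Amber, at S of 20.4 by then, holds 0% of Imd2.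

The runs come from a simulation from invented constants, and the scatter is random.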